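Disconnecting ring C of the flavanone at O1–C2 and C3–C4 underlies the whole route. O1–C8a–C4a–C4 on the fully substituted ring A is treated as an ortho-quinone methide oxa-diene whose C4 carries a methoxy group, and C2–C3 with ring B is styrene. A chiral Brønsted acid unites a hexasubstituted salicylaldehyde, trimethyl orthoformate and styrene in one enantioselective hetero-Diels–Alder step that closes ring C and sets C2. The precursor has a single free phenol (the future O1), three methyl ethers, and the benzyl-protected 2-hydroxy-5-methoxybenzyl arm at the future C8. The benzyl ether is kept because one BCl3 treatment at the end frees both phenols.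

Key step: step 5

Assumption: flavan numbering is used throughout, and (2S,4S) in the cycloadduct is the 2,4-cis isomer. The sense of induction of the chiral acid cannot be predicted, so whichever catalyst antipode favours the 2S series is the one used.

Step 1
Reactants: 1 2-hydroxy-5-methoxybenzaldehyde
Product: 2 2-(benzyloxy)-5-methoxybenzaldehyde
Conditions: BnBr, K2CO3, DMF, rt
Reagents that add atoms: benzyl bromide, BrCc1ccccc1
Why: Williamson etherification of the phenoxide with a benzylic bromide is routine, and the aldehyde is inert to carbonate.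

Step 2
Reactants: 2 2-(benzyloxy)-5-methoxybenzaldehyde
Product: 3 [2-(benzyloxy)-5-methoxyphenyl]methanol
Conditions: NaBH4, MeOH/THF, 0 °C
Reagents that add atoms: none
Why: Borohydride reduction of an aromatic aldehyde should give the benzylic alcohol cleanly and leaves the aryl ethers untouched.

Step 3
Reactants: 3 [2-(benzyloxy)-5-methoxyphenyl]methanol; 4 3,4,5-trimethoxyphenol
Product: 5 2-[2-(benzyloxy)-5-methoxybenzyl]-3,4,5-trimethoxyphenol
Conditions: 4 (3 equiv), TsOH·H2O (10 mol%), HFIP, rt, slow addition of 3
Reagents that add atoms: none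
Why: In this dehydrative Friedel–Crafts benzylation the ortho-alkoxy-stabilised benzylic cation is captured by the phloroglucinol-type phenol 4, whose two free positions are equivalent by symmetry, and the excess of 4 should suppress double benzylation.

Step 4
Reactants: 5 2-[2-(benzyloxy)-5-methoxybenzyl]-3,4,5-trimethoxyphenol
Product: 6 3-[2-(benzyloxy)-5-methoxybenzyl]-2-hydroxy-4,5,6-trimethoxybenzaldehyde
Conditions: MgCl2, Et3N, (CH2O)n, MeCN, reflux; aq. HCl work-up
Reagents that add atoms: paraformaldehyde (as formaldehyde), C=O
Why: In the Casnati–Skattebøl ortho-formylation the magnesium phenoxide delivers formaldehyde to the only free ring position, which is ortho to the hydroxyl, and excess formaldehyde acts as hydride acceptor to give the aldehyde.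

Step 5
Reactants: 6 3-[2-(benzyloxy)-5-methoxybenzyl]-2-hydroxy-4,5,6-trimethoxybenzaldehyde; 7 trimethyl orthoformate; 8 styrene
Product: 11 (2S,4S)-8-[2-(benzyloxy)-5-methoxybenzyl]-4,5,6,7-tetramethoxyflavan, via dimethyl acetal 9 (not isolated), via methoxy ortho-quinone methide 10 (not isolated)
Conditions: 3,3'-bis(2,4,6-triisopropylphenyl)-BINOL N-triflylphosphoramide (10 mol%, one antipode), 7 (1.5 equiv), 8 (5 equiv), 5 Å MS, toluene, −20 °C
Reagents that add atoms: none
Why: Proposed new method: acid-catalysed acetal exchange with 7 turns the aldehyde of 6 into acetal 9, and loss of methanol gives the methoxy-substituted ortho-quinone methide 10, held as a hydrogen-bonded ion pair by the chiral phosphoramidate; the styrene CH2 then attacks the exocyclic carbon (future C4) while the phenolic oxygen closes on the developing benzylic carbon (future C2) in a concerted, asynchronous inverse-electron-demand hetero-Diels–Alder reaction. The closest known chemistry is the racemic Lewis acid three-component coupling of salicylaldehydes, orthoformates and styrenes to 2,4-cis-4-alkoxy-2-arylchromans, together with chiral Brønsted acid-controlled [4+2] cycloadditions of ortho-quinone methides with activated styrenes. Ring C is closed by an intermolecular [4+2] cycloaddition, four atoms (O1–C8a–C4a–C4) coming from the heterodiene and two from the alkene, with formation of O1–C2 and C3–C4. C2 is set by the catalyst, whose chiral pocket leaves one face of the bound heterodiene open to the alkene, and C4 follows from the endo transition state that places phenyl and methoxy cis, a relationship that is erased later. The step needs regioselectivity (oxygen to the benzylic carbon), secured by the polarity of styrene and by the single free phenol of 6, and chemoselectivity for the alkene over arene nucleophiles, secured by the fully substituted ring A and the excess of styrene. The three methoxy donors on ring A allow ionisation to 10 at low temperature, and the sieves take up methanol so that the equilibrium is not pushed back to 9.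

Step 6
Reactants: 11 (2S,4S)-8-[2-(benzyloxy)-5-methoxybenzyl]-4,5,6,7-tetramethoxyflavan
Product: 12 (2S)-8-[2-(benzyloxy)-5-methoxybenzyl]-5,6,7-trimethoxyflavan-4-ol (mixture of C4 epimers)
Conditions: 0.1 M HCl, THF/H2O (2:1), rt
Reagents that add atoms: water, O
Why: In this SN1 solvolysis the C4 ether, benzylic to a ring with O1, 5-OMe and 7-OMe donors, ionises under dilute acid and the cation is trapped by the large excess of water, while C2 is not involved and the C4 configuration is irrelevant.

Step 7
Reactants: 12 (2S)-8-[2-(benzyloxy)-5-methoxybenzyl]-5,6,7-trimethoxyflavan-4-ol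
Product: 13 (2S)-8-[2-(benzyloxy)-5-methoxybenzyl]-5,6,7-trimethoxyflavanone
Conditions: Dess–Martin periodinane, NaHCO3 (buffer), CH2Cl2, 0 °C to rt
Reagents that add atoms: none
Why: Dess–Martin oxidation of a secondary benzylic alcohol under buffered, non-basic conditions should leave the doubly benzylic C8 methylene alone and cannot open the pyranone ring, so C2 keeps its configuration.

Step 8
Reactants: 13 (2S)-8-[2-(benzyloxy)-5-methoxybenzyl]-5,6,7-trimethoxyflavanone
Product: 14 (2S)-5-hydroxy-8-(2-hydroxy-5-methoxybenzyl)-6,7-dimethoxyflavanone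
Conditions: BCl3 (4 equiv), C6HMe5 (3 equiv), CH2Cl2, −78 to 0 °C; MeOH quench
Reagents that add atoms: none
Why: In this Lewis acid ether cleavage BCl3 removes the aryl benzyl ether at low temperature, with the benzyl cation trapped by pentamethylbenzene, and, by chelation to the C4 carbonyl, cleaves only the peri 5-methoxy group, so the other three methyl ethers and C2 should be unaffected.

Compound list
1 | 2-hydroxy-5-methoxybenzaldehyde | COc1ccc(O)c(C=O)c1 | starting material
2 | 2-(benzyloxy)-5-methoxybenzaldehyde | COc1ccc(OCc2ccccc2)c(C=O)c1 | intermediate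
3 | [2-(benzyloxy)-5-methoxyphenyl]methanol | COc1ccc(OCc2ccccc2)c(CO)c1 | intermediate
4 | 3,4,5-trimethoxyphenol | COc1cc(O)cc(OC)c1OC | starting material
5 | 2-[2-(benzyloxy)-5-methoxybenzyl]-3,4,5-trimethoxyphenol | COc1ccc(OCc2ccccc2)c(Cc2c(O)cc(OC)c(OC)c2OC)c1 | intermediate
6 | 3-[2-(benzyloxy)-5-methoxybenzyl]-2-hydroxy-4,5,6-trimethoxybenzaldehyde | COc1ccc(OCc2ccccc2)c(Cc2c(OC)c(OC)c(OC)c(C=O)c2O)c1 | intermediate
7 | trimethyl orthoformate | COC(OC)OC | starting material
8 | styrene | C=Cc1ccccc1 | starting material
9 | 2-[2-(benzyloxy)-5-methoxybenzyl]-6-(dimethoxymethyl)-3,4,5-trimethoxyphenol (dimethyl acetal of 6) | COc1ccc(OCc2ccccc2)c(Cc2c(OC)c(OC)c(OC)c(C(OC)OC)c2O)c1 | intermediate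
10 | 2-[2-(benzyloxy)-5-methoxybenzyl]-3,4,5-trimethoxy-6-(methoxymethylidene)cyclohexa-2,4-dien-1-one (exocyclic C=C geometry not fixed, since the isomers interconvert through the protonated form) | COC=C1C(=O)C(Cc2cc(OC)ccc2OCc2ccccc2)=C(OC)C(OC)=C1OC | intermediate
11 | (2S,4S)-8-[2-(benzyloxy)-5-methoxybenzyl]-4,5,6,7-tetramethoxyflavan (2-phenyl and 4-methoxy cis) | COc1ccc(OCc2ccccc2)c(Cc2c(OC)c(OC)c(OC)c3c2O[C@H](c2ccccc2)C[C@@H]3OC)c1 | intermediate
12 | (2S)-8-[2-(benzyloxy)-5-methoxybenzyl]-5,6,7-trimethoxyflavan-4-ol (C4 epimer mixture) | COc1ccc(OCc2ccccc2)c(Cc2c(OC)c(OC)c(OC)c3c2O[C@H](c2ccccc2)CC3O)c1 | intermediate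
13 | (2S)-8-[2-(benzyloxy)-5-methoxybenzyl]-5,6,7-trimethoxyflavanone | COc1ccc(OCc2ccccc2)c(Cc2c(OC)c(OC)c(OC)c3c2O[C@H](c2ccccc2)CC3=O)c1 | intermediate
14 | (2S)-5-hydroxy-8-(2-hydroxy-5-methoxybenzyl)-6,7-dimethoxyflavanone | COc1ccc(O)c(Cc2c(OC)c(OC)c(O)c3c2O[C@H](c2ccccc2)CC3=O)c1 | target

Total step count: 8. Longest linear sequence: 8 steps (1 to 14).

Steps most likely to fail

Step 5. The stabilised heterodiene may react too slowly with unactivated styrene, the chiral anion may discriminate the two faces poorly, or styrene may oligomerise under the acid. The fallback uses known chemistry, sets out from 3 and returns at 13. Alcohol 3 C-benzylates commercial 1-(6-hydroxy-2,3,4-trimethoxyphenyl)ethan-1-one F1 at its only free ring position (TsOH·H2O, HFIP, rt) to give 1-{3-[2-(benzyloxy)-5-methoxybenzyl]-2-hydroxy-4,5,6-trimethoxyphenyl}ethan-1-one F2. Heating with N,N-dimethylformamide dimethyl acetal (neat, 90 °C) gives (E)-1-{3-[2-(benzyloxy)-5-methoxybenzyl]-2-hydroxy-4,5,6-trimethoxyphenyl}-3-(dimethylamino)prop-2-en-1-one F3. This closes with loss of dimethylamine (aq. HCl, CH2Cl2, rt) to 8-[2-(benzyloxy)-5-methoxybenzyl]-5,6,7-trimethoxy-4H-chromen-4-one F4. Enantioselective conjugate addition of phenylboronic acid to the chromone then gives flavanone 13, using Pd(OCOCF3)2 (divalent palladium), the t-BuPyOX antipode that leads to 2S, NH4PF6, H2O and ClCH2CH2Cl at 60 °C. Steps 6 and 7 are then not needed.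

Step 8. Excess Lewis acid may also cleave the 6-methoxy group. It may open the pyranone to the chalcone, which would erode C2 and scramble the 8- and 6-benzyl isomers on re-closure. Benzyl cation may also re-add to the electron-rich rings. The fallback sets out from 13 and returns at 14, and it separates the two deprotections. Hydrogenolysis (H2, 10% Pd/C, EtOAc, rt) removes the benzyl group without any cation and gives (2S)-8-(2-hydroxy-5-methoxybenzyl)-5,6,7-trimethoxyflavanone F5. Chelation-controlled demethylation with a limited amount of MgI2 (as its diethyl etherate, THF, rt to 50 °C) then cleaves only the peri 5-methyl ether and gives 14.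

Step 6. The C4 cation may lose a C3 proton (E1) to give the flav-3-ene instead of being captured by water, or the exchange may stall short of completion. The fallback sets out from 11 and returns at 13, and it replaces solvolysis by hydride abstraction. DDQ in CH2Cl2/pH 7 buffer at 0 °C removes the C4 hydride, which is activated by both the ether oxygen and ring A. The resulting oxocarbenium ion is hydrolysed directly to ketone 13, so 12 and step 7 are bypassed. This fallback passes through no new compound (F0). The α-alkoxy C4–H is far more hydridic than the C8 methylene, which should secure the site selectivity.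

Further compounds
F1 | step 5 | 1-(6-hydroxy-2,3,4-trimethoxyphenyl)ethan-1-one | CC(=O)c1c(O)cc(OC)c(OC)c1OC
F2 | step 5 | 1-{3-[2-(benzyloxy)-5-methoxybenzyl]-2-hydroxy-4,5,6-trimethoxyphenyl}ethan-1-one | COc1ccc(OCc2ccccc2)c(Cc2c(OC)c(OC)c(OC)c(C(C)=O)c2O)c1
F3 | step 5 | (E)-1-{3-[2-(benzyloxy)-5-methoxybenzyl]-2-hydroxy-4,5,6-trimethoxyphenyl}-3-(dimethylamino)prop-2-en-1-one | COc1ccc(OCc2ccccc2)c(Cc2c(OC)c(OC)c(OC)c(C(=O)/C=C/N(C)C)c2O)c1
F4 | step 5 | 8-[2-(benzyloxy)-5-methoxybenzyl]-5,6,7-trimethoxy-4H-chromen-4-one | COc1ccc(OCc2ccccc2)c(Cc2c(OC)c(OC)c(OC)c3c2occc3=O)c1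
F5 | step 8 | (2S)-8-(2-hydroxy-5-methoxybenzyl)-5,6,7-trimethoxyflavanone | COc1ccc(O)c(Cc2c(OC)c(OC)c(OC)c3c2O[C@H](c2ccccc2)CC3=O)c1
F0 | step 6 | none | none
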